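**Retrosynthetic overview** (labdane numbering in the text: ring A = C1–C5/C10, ring B = C5–C10)

1. The senecioate is put on last, on the equatorial C2 alcohol, which comes from the C2 ketone of a Δ7-decalinone.
2. Enabling feature: the C2 oxygen is 1,3 to the quaternary ring-fusion carbon C10 through C1, and C10 is 1,6 to C9 next to the endocyclic C7=C8 alkene. A cyclopentane-fused cyclopropanol (OH on C2, CH2 = C1 bridging C2/C10) should therefore give, by O-radical β-scission, the ring-A cyclohexanone (5→6) and a tertiary C10 radical that closes ring B at C9 and expels a sulfonyl group from C7.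
3. That substrate is cut at C6–C7 into a lithiated allyl sulfone and a C6 iodide carrying a regiodefined silyl enol ether, which is cyclopropanated after the union.
4. The iodide arises by TMSI opening of a bicyclo[3.1.0]hexan-2-one, made from 2,4,4-trimethylcyclopentenone by CBS reduction and directed Simmons–Smith reaction (sets C5). The sulfone (C7–C9, C11–C17, C13 stereocentre) comes from (S)-linalool.
5. Ring order: purchased cyclopentane → first fused cyclopropane (C6, opened again) → second fused cyclopropane (C1) → ring A by one-carbon enlargement and ring B by 6-endo closure in the same operation.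

Key step: step 14

Remark: (S)-(+)-linalool is taken as purchasable in enantiopure form; the sulfone-bearing carbon (C7) in 14–16 and the two cyclopropane centres in 15–16 are formed without control because step 14 erases them.

Step 1
Reactants: 1 4,4-dimethylcyclopent-2-en-1-one
Product: 2 2-iodo-4,4-dimethylcyclopent-2-en-1-one
Conditions: I2, pyridine/CH2Cl2, 0 °C → rt
Reagents that add atoms: iodine, II
Why: Pyridine-mediated (Baylis–Hillman-type) α-iodination of a cycloalkenone is general for 4,4-disubstituted enones and installs the handle for the C10 methyl group without forming a stereocentre.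

Step 2
Reactants: 2 2-iodo-4,4-dimethylcyclopent-2-en-1-one
Product: 3 2,4,4-trimethylcyclopent-2-en-1-one
Conditions: Me4Sn, Pd2(dba)3 (cat.), AsPh3 (cat.), CuI (cat.), NMP, 80 °C
Reagents that add atoms: tetramethylstannane, C[Sn](C)(C)C
Why: Stille coupling of an α-iodoenone under ligand-accelerated, copper-assisted conditions is a standard route to α-alkyl enones and forms no stereocentre.

Step 3
Reactants: 3 2,4,4-trimethylcyclopent-2-en-1-one
Product: 4 (1S)-2,4,4-trimethylcyclopent-2-en-1-ol
Conditions: (R)-Me-CBS (cat.), BH3·SMe2, THF, −20 °C; MeOH, aqueous work-up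
Reagents that add atoms: none
Why: Corey–Bakshi–Shibata 1,2-reduction, in which the α-methylated alkenyl arm acts as the large group and the CH2 arm as the small one, so that the (R)-oxazaborolidine should deliver hydride to the face giving the (S)-carbinol.

Step 4
Reactants: 4 (1S)-2,4,4-trimethylcyclopent-2-en-1-ol
Product: 5 (1R,2S,5R)-1,4,4-trimethylbicyclo[3.1.0]hexan-2-ol
Conditions: Et2Zn, CH2I2, CH2Cl2, 0 °C → rt
Reagents that add atoms: diiodomethane, ICI
Why: Hydroxyl-directed Simmons–Smith (Furukawa) cyclopropanation delivers CH2 to the alkene face syn to the oxygen, which sets the future C5 (and transiently C10) from the CBS-derived carbinol.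

Step 5
Reactants: 5 (1R,2S,5R)-1,4,4-trimethylbicyclo[3.1.0]hexan-2-ol
Product: 6 (1R,5R)-1,4,4-trimethylbicyclo[3.1.0]hexan-2-one
Conditions: Dess–Martin periodinane, CH2Cl2, 0 °C → rt
Reagents that add atoms: none
Why: Dess–Martin oxidation of a secondary cyclopropylcarbinol is neutral and leaves the cyclopropane and both ring-fusion centres untouched.

Step 6
Reactants: 6 (1R,5R)-1,4,4-trimethylbicyclo[3.1.0]hexan-2-one
Product: 7 {[(3R)-3-(iodomethyl)-2,4,4-trimethylcyclopent-1-en-1-yl]oxy}trimethylsilane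
Conditions: TMSI, HMDS (cat.), CH2Cl2, −40 → 0 °C; Et3N, pentane, non-acidic work-up, used crude
Reagents that add atoms: iodotrimethylsilane, C[Si](C)(C)I
Why: Homo-conjugate ring opening of a cyclopropyl ketone by TMSI, in which iodide attacks the unhindered CH2 and the exocyclic cyclopropane bond aligned with the carbonyl π system breaks, should give the regiodefined tetrasubstituted silyl enol ether and the C6 iodide while C5 is not touched.

Step 7
Reactants: 8 (S)-(+)-linalool [(3S)-3,7-dimethylocta-1,6-dien-3-ol]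
Product: 9 triethyl{[(3S)-3,7-dimethylocta-1,6-dien-3-yl]oxy}silane
Conditions: TESOTf, 2,6-lutidine, CH2Cl2, −78 → 0 °C
Reagents that add atoms: triethylsilyl trifluoromethanesulfonate, CC[Si](CC)(CC)OS(=O)(=O)C(F)(F)F
Why: Silylation of a tertiary allylic alcohol with a silyl triflate and a hindered base is reliable and does not touch C13.

Step 8
Reactants: 9 triethyl{[(3S)-3,7-dimethylocta-1,6-dien-3-yl]oxy}silane
Product: 10 (2E,6S)-2,6-dimethyl-6-[(triethylsilyl)oxy]octa-2,7-dien-1-ol
Conditions: SeO2 (cat.), t-BuOOH, salicylic acid (cat.), CH2Cl2, rt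
Reagents that add atoms: tert-butyl hydroperoxide, CC(C)(C)OO
Why: Riley allylic oxidation (ene reaction then [2,3]-sigmatropic shift) attacks the trisubstituted alkene at its (E)-methyl group and should give the (E)-allylic alcohol, the vinyl group having no allylic hydrogen.

Step 9
Reactants: 10 (2E,6S)-2,6-dimethyl-6-[(triethylsilyl)oxy]octa-2,7-dien-1-ol
Product: 11 {[(3S,6E)-8-bromo-3,7-dimethylocta-1,6-dien-3-yl]oxy}triethylsilane
Conditions: CBr4, PPh3, CH2Cl2, −20 °C
Reagents that add atoms: tetrabromomethane, BrC(Br)(Br)Br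
Why: Appel bromination of the primary allylic alcohol proceeds by SN2 at CH2 under neutral conditions that keep the silyl ether and the E geometry.

Step 10
Reactants: 11 {[(3S,6E)-8-bromo-3,7-dimethylocta-1,6-dien-3-yl]oxy}triethylsilane
Product: 12 triethyl{[(3S,6E)-3,7-dimethyl-8-(phenylsulfonyl)octa-1,6-dien-3-yl]oxy}silane
Conditions: PhSO2Na, DMF, rt
Reagents that add atoms: sodium benzenesulfinate, [Na+].[O-]S(=O)c1ccccc1
Why: S-Alkylation of the sulfinate by the primary allylic bromide (SN2) in a dipolar aprotic solvent should give the allyl sulfone with the E alkene retained.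

Step 11
Reactants: 12 triethyl{[(3S,6E)-3,7-dimethyl-8-(phenylsulfonyl)octa-1,6-dien-3-yl]oxy}silane; 7 {[(3R)-3-(iodomethyl)-2,4,4-trimethylcyclopent-1-en-1-yl]oxy}trimethylsilane
Product: 14 {[(3R)-3-[(3E,7S)-3,7-dimethyl-2-(phenylsulfonyl)-7-[(triethylsilyl)oxy]nona-3,8-dien-1-yl]-2,4,4-trimethylcyclopent-1-en-1-yl]oxy}trimethylsilane, via lithiated sulfone 13 (not isolated)
Conditions: 12, n-BuLi, THF/DMPU, −78 °C; then 7, −78 → 0 °C
Reagents that add atoms: none
Why: α-Alkylation of a lithiated allyl sulfone with a β-branched primary iodide is an SN2 reaction of the kind used for steroid side chains, the soft carbanion should leave the silyl enol ether intact, and the new sulfone-bearing centre (C7) forms as an inconsequential epimer mixture.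

Step 12
Reactants: 14 {[(3R)-3-[(3E,7S)-3,7-dimethyl-2-(phenylsulfonyl)-7-[(triethylsilyl)oxy]nona-3,8-dien-1-yl]-2,4,4-trimethylcyclopent-1-en-1-yl]oxy}trimethylsilane
Product: 15 {[(1S,4R,5S)-4-[(3E,7S)-3,7-dimethyl-2-(phenylsulfonyl)-7-[(triethylsilyl)oxy]nona-3,8-dien-1-yl]-3,3,5-trimethylbicyclo[3.1.0]hexan-1-yl]oxy}trimethylsilane
Conditions: Et2Zn, CH2I2, CH2Cl2, 0 °C
Reagents that add atoms: diiodomethane, ICI
Why: Simmons–Smith (Furukawa) cyclopropanation should select the electron-rich tetrasubstituted silyl enol ether over the sulfone-deactivated trisubstituted alkene and the hindered vinyl group and occur anti to the C5 side chain, both new centres being erased in step 14.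

Step 13
Reactants: 15 {[(1S,4R,5S)-4-[(3E,7S)-3,7-dimethyl-2-(phenylsulfonyl)-7-[(triethylsilyl)oxy]nona-3,8-dien-1-yl]-3,3,5-trimethylbicyclo[3.1.0]hexan-1-yl]oxy}trimethylsilane
Product: 16 (1S,4R,5S)-4-[(3E,7S)-3,7-dimethyl-2-(phenylsulfonyl)-7-[(triethylsilyl)oxy]nona-3,8-dien-1-yl]-3,3,5-trimethylbicyclo[3.1.0]hexan-1-ol
Conditions: TBAF/AcOH (1:1), THF, −20 °C
Reagents that add atoms: none
Why: Buffered fluoride desilylation should cleave the trimethylsilyl ether of the cyclopropanol far faster than the hindered tertiary triethylsilyl ether, and the acetic acid buffer suppresses base-induced opening of the cyclopropanol.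

Step 14
Reactants: 16 (1S,4R,5S)-4-[(3E,7S)-3,7-dimethyl-2-(phenylsulfonyl)-7-[(triethylsilyl)oxy]nona-3,8-dien-1-yl]-3,3,5-trimethylbicyclo[3.1.0]hexan-1-ol
Product: 20 (4aR,8R,8aR)-4,4,7,8a-tetramethyl-8-[(3S)-3-methyl-3-[(triethylsilyl)oxy]pent-4-en-1-yl]-3,4,4a,5,8,8a-hexahydronaphthalen-2(1H)-one, via alkoxyl radical 17 (not isolated), via ring-enlarged C10 radical 18 (not isolated), via cyclised C8 radical 19 (not isolated)
Conditions: [Ir(dF(CF3)ppy)2(5,5′-d(CF3)bpy)]PF6 (2 mol %), 2,4,6-collidine, degassed PhCF3 (0.01 M), blue LEDs, rt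
Reagents that add atoms: none
Why: Proposed new method: excited Ir(III)/collidine proton-coupled electron transfer at the cyclopropanol O–H should give alkoxyl radical 17, whose β-scission of the internal C2–C10 cyclopropane bond enlarges the cyclopentane by C1 to the ring-A cyclohexanone and leaves the tertiary C10 radical 18; the closest known reaction types are the Fe(III)-mediated ring expansion–cyclisation of 1-siloxybicyclo[n.1.0]alkanes, the photocatalytic ring-opening allylation of cycloalkanols with allyl sulfones, and the C10-radical 6-endo step of Ti(III) epoxypolyene cyclisations. Radical 18 closes ring B by 6-endo-trig addition to C9 of the (E)-C8=C9 alkene, and the tertiary C8 radical 19 expels PhSO2• from C7, which fixes the alkene at C7=C8 and is reduced by Ir(II) to sulfinate, so the cycle is redox-neutral. C10 is controlled by the preset C5 centre, whose tether lies equatorial in a chair-like transition state so that the C9–C10 bond forms on the face of H5 (trans-decalin, axial methyl), and C9 is controlled by the E alkene geometry, which places the C11 chain equatorial. The step needs internal rather than external cyclopropane scission (secured by the C10 methyl group, which makes the ring-enlarged radical tertiary), 6-endo rather than 5-exo closure (secured by the fully substituted C8, since 5-exo would join two quaternary carbons), and cyclisation before radical quenching (secured by the absence of hydrogen-atom or halogen donors and by high dilution).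

Step 15
Reactants: 20 (4aR,8R,8aR)-4,4,7,8a-tetramethyl-8-[(3S)-3-methyl-3-[(triethylsilyl)oxy]pent-4-en-1-yl]-3,4,4a,5,8,8a-hexahydronaphthalen-2(1H)-one
Product: 21 (4aR,8R,8aR)-8-[(3S)-3-hydroxy-3-methylpent-4-en-1-yl]-4,4,7,8a-tetramethyl-3,4,4a,5,8,8a-hexahydronaphthalen-2(1H)-one
Conditions: TBAF, THF, rt
Reagents that add atoms: none
Why: Fluoride-mediated desilylation removes the tertiary triethylsilyl ether under non-acidic conditions that spare the ionisable tertiary allylic alcohol.

Step 16
Reactants: 21 (4aR,8R,8aR)-8-[(3S)-3-hydroxy-3-methylpent-4-en-1-yl]-4,4,7,8a-tetramethyl-3,4,4a,5,8,8a-hexahydronaphthalen-2(1H)-one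
Product: 22 (2R,4aR,8R,8aR)-8-[(3S)-3-hydroxy-3-methylpent-4-en-1-yl]-4,4,7,8a-tetramethyl-1,2,3,4,4a,5,8,8a-octahydronaphthalen-2-ol
Conditions: Li, NH3(l)/THF, t-BuOH, −78 °C; solid NH4Cl
Reagents that add atoms: none
Why: Dissolving-metal reduction of a cyclohexanone is under thermodynamic control and should give the equatorial C2 alcohol (on the face of H5, away from the C10 and axial C4 methyl groups), while the isolated alkenes and the C13 alkoxide are inert.

Step 17
Reactants: 22 (2R,4aR,8R,8aR)-8-[(3S)-3-hydroxy-3-methylpent-4-en-1-yl]-4,4,7,8a-tetramethyl-1,2,3,4,4a,5,8,8a-octahydronaphthalen-2-ol; 23 3-methylbut-2-enoyl chloride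
Product: 24 (2R,4aR,8R,8aR)-8-[(3S)-3-hydroxy-3-methylpent-4-en-1-yl]-4,4,7,8a-tetramethyl-1,2,3,4,4a,5,8,8a-octahydronaphthalen-2-yl 3-methylbut-2-enoate
Conditions: pyridine, DMAP (cat.), CH2Cl2, 0 °C
Reagents that add atoms: none
Why: Acylation with an acid chloride under nucleophilic catalysis should esterify the unhindered equatorial secondary alcohol selectively over the tertiary allylic alcohol, with retention at C2.

**Compound list**

1 | 4,4-dimethylcyclopent-2-en-1-one | CC1(C)C=CC(=O)C1 | starting material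
2 | 2-iodo-4,4-dimethylcyclopent-2-en-1-one | CC1(C)C=C(I)C(=O)C1 | intermediate
3 | 2,4,4-trimethylcyclopent-2-en-1-one | CC1=CC(C)(C)CC1=O | intermediate
4 | (1S)-2,4,4-trimethylcyclopent-2-en-1-ol | CC1=CC(C)(C)C[C@@H]1O | intermediate
5 | (1R,2S,5R)-1,4,4-trimethylbicyclo[3.1.0]hexan-2-ol | CC1(C)C[C@H](O)[C@]2(C)C[C@H]12 | intermediate
6 | (1R,5R)-1,4,4-trimethylbicyclo[3.1.0]hexan-2-one | CC1(C)CC(=O)[C@]2(C)C[C@H]12 | intermediate
7 | {[(3R)-3-(iodomethyl)-2,4,4-trimethylcyclopent-1-en-1-yl]oxy}trimethylsilane | IC[C@@H]1C(C)(C)CC(O[Si](C)(C)C)=C1C | intermediate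
8 | (S)-(+)-linalool | C=C[C@@](C)(O)CCC=C(C)C | starting material
9 | triethyl{[(3S)-3,7-dimethylocta-1,6-dien-3-yl]oxy}silane | C=C[C@@](C)(O[Si](CC)(CC)CC)CCC=C(C)C | intermediate
10 | (2E,6S)-2,6-dimethyl-6-[(triethylsilyl)oxy]octa-2,7-dien-1-ol | C=C[C@@](C)(O[Si](CC)(CC)CC)CC/C=C(\C)CO | intermediate
11 | {[(3S,6E)-8-bromo-3,7-dimethylocta-1,6-dien-3-yl]oxy}triethylsilane | C=C[C@@](C)(O[Si](CC)(CC)CC)CC/C=C(\C)CBr | intermediate
12 | triethyl{[(3S,6E)-3,7-dimethyl-8-(phenylsulfonyl)octa-1,6-dien-3-yl]oxy}silane | C=C[C@@](C)(O[Si](CC)(CC)CC)CC/C=C(\C)CS(=O)(=O)c1ccccc1 | intermediate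
13 | α-lithio derivative of 12 (lithium on the CH–SO2Ph carbon) | C=C[C@@](C)(O[Si](CC)(CC)CC)CC/C=C(\C)C([Li])S(=O)(=O)c1ccccc1 | intermediate
14 | {[(3R)-3-[(3E,7S)-3,7-dimethyl-2-(phenylsulfonyl)-7-[(triethylsilyl)oxy]nona-3,8-dien-1-yl]-2,4,4-trimethylcyclopent-1-en-1-yl]oxy}trimethylsilane (epimers at the sulfone carbon) | C=C[C@@](C)(O[Si](CC)(CC)CC)CC/C=C(\C)C(S(=O)(=O)c1ccccc1)C[C@@H]2C(C)(C)CC(O[Si](C)(C)C)=C2C | intermediate
15 | {[(1S,4R,5S)-4-[(3E,7S)-3,7-dimethyl-2-(phenylsulfonyl)-7-[(triethylsilyl)oxy]nona-3,8-dien-1-yl]-3,3,5-trimethylbicyclo[3.1.0]hexan-1-yl]oxy}trimethylsilane (epimers at the sulfone carbon) | C=C[C@@](C)(O[Si](CC)(CC)CC)CC/C=C(\C)C(S(=O)(=O)c1ccccc1)C[C@@H]2C(C)(C)C[C@@]3(O[Si](C)(C)C)C[C@@]23C | intermediate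
16 | (1S,4R,5S)-4-[(3E,7S)-3,7-dimethyl-2-(phenylsulfonyl)-7-[(triethylsilyl)oxy]nona-3,8-dien-1-yl]-3,3,5-trimethylbicyclo[3.1.0]hexan-1-ol (epimers at the sulfone carbon) | C=C[C@@](C)(O[Si](CC)(CC)CC)CC/C=C(\C)C(S(=O)(=O)c1ccccc1)C[C@@H]2C(C)(C)C[C@@]3(O)C[C@@]23C | intermediate
17 | alkoxyl radical of 16 (oxygen-centred, on the cyclopropane bridgehead C2) | C=C[C@@](C)(O[Si](CC)(CC)CC)CC/C=C(\C)C(S(=O)(=O)c1ccccc1)C[C@@H]2C(C)(C)C[C@@]3([O])C[C@@]23C | intermediate
18 | ring-enlarged C10 radical (1,5,5-trimethyl-3-oxocyclohexyl radical with the sulfone side chain on the ring carbon between the radical centre and the gem-dimethyl carbon) | C=C[C@@](C)(O[Si](CC)(CC)CC)CC/C=C(\C)C(S(=O)(=O)c1ccccc1)C[C@@H]2C(C)(C)CC(=O)C[C]2C | intermediate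
19 | cyclised C8 radical (trans-decalin-2-one, radical at C8, PhSO2 on C7) | C=C[C@@](C)(O[Si](CC)(CC)CC)CC[C@@H]1[C](C)C(S(=O)(=O)c3ccccc3)C[C@@H]2C(C)(C)CC(=O)C[C@@]12C | intermediate
20 | (4aR,8R,8aR)-4,4,7,8a-tetramethyl-8-[(3S)-3-methyl-3-[(triethylsilyl)oxy]pent-4-en-1-yl]-3,4,4a,5,8,8a-hexahydronaphthalen-2(1H)-one | C=C[C@@](C)(O[Si](CC)(CC)CC)CC[C@@H]1C(C)=CC[C@@H]2C(C)(C)CC(=O)C[C@@]12C | intermediate
21 | (4aR,8R,8aR)-8-[(3S)-3-hydroxy-3-methylpent-4-en-1-yl]-4,4,7,8a-tetramethyl-3,4,4a,5,8,8a-hexahydronaphthalen-2(1H)-one | C=C[C@@](C)(O)CC[C@@H]1C(C)=CC[C@@H]2C(C)(C)CC(=O)C[C@@]12C | intermediate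
22 | (2R,4aR,8R,8aR)-8-[(3S)-3-hydroxy-3-methylpent-4-en-1-yl]-4,4,7,8a-tetramethyl-1,2,3,4,4a,5,8,8a-octahydronaphthalen-2-ol | C=C[C@@](C)(O)CC[C@@H]1C(C)=CC[C@@H]2C(C)(C)C[C@@H](O)C[C@@]12C | intermediate
23 | 3-methylbut-2-enoyl chloride | CC(C)=CC(=O)Cl | starting material
24 | (2R,4aR,8R,8aR)-8-[(3S)-3-hydroxy-3-methylpent-4-en-1-yl]-4,4,7,8a-tetramethyl-1,2,3,4,4a,5,8,8a-octahydronaphthalen-2-yl 3-methylbut-2-enoate | C=C[C@@](C)(O)CC[C@@H]1C(C)=CC[C@@H]2C(C)(C)C[C@@H](OC(=O)C=C(C)C)C[C@@]12C | target

**Step count:** 17 steps in total; longest linear sequence 13 steps (steps 1–6, then 11–17); the sulfone branch (steps 7–10) is 4 steps.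

**Steps most likely to fail**

Step 14 (proposed new method). The process at risk is quenching of the tertiary C10 radical 18 before the 6-endo closure (back electron transfer, or a 1,6-hydrogen shift from the C8 methyl group), or inefficient O–H activation of 16. The fallback uses known chemistry, sets out from silyl ether 15 and comes back at 20. Ito–Saegusa ring enlargement of 15 with FeCl3 in DMF/pyridine at 0 °C, in which the ring-enlarged radical is trapped at once by chlorine transfer, should give the tertiary β-chloro ketone with ring A already six-membered, (4R)-3-chloro-4-[(3E,7S)-3,7-dimethyl-2-(phenylsulfonyl)-7-[(triethylsilyl)oxy]nona-3,8-dien-1-yl]-3,5,5-trimethylcyclohexan-1-one F1. Slow addition of (Me3Si)3SiH/AIBN in toluene at 90 °C then regenerates the C10 radical by chlorine abstraction in a medium without oxidant, and radical cyclisation with β-sulfonyl elimination should give 20.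

Step 11. The process at risk is a slow SN2 displacement at the β-branched CH2I, during which the carbanion attacks silicon and the regiodefined enol ether is lost. The fallback sets out from 7 and comes back at 15 by inverting the order of union and cyclopropanation. Iodide 7 is first cyclopropanated (Et2Zn, CH2I2) to the base-stable {[(1S,4R,5S)-4-(iodomethyl)-3,3,5-trimethylbicyclo[3.1.0]hexan-1-yl]oxy}trimethylsilane F2, which tolerates forcing alkylation with 13 (THF/HMPA, rt, excess carbanion) and should give 15 directly.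

Step 16. The process at risk is incomplete thermodynamic control at C2 or partial reduction of the terminal vinyl group. The fallback sets out from 21 and comes back at 24. L-Selectride at −78 °C attacks along the equatorial direction, because the axial trajectory is blocked by the C10 and axial C4 methyl groups, and should give the axial alcohol (2S,4aR,8R,8aR)-8-[(3S)-3-hydroxy-3-methylpent-4-en-1-yl]-4,4,7,8a-tetramethyl-1,2,3,4,4a,5,8,8a-octahydronaphthalen-2-ol F3. Mitsunobu esterification of F3 with 3-methylbut-2-enoic acid (PPh3, DIAD) inverts C2 and should give 24 directly, the tertiary alcohol being inert.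

**Further compounds**

F1 | step 14 | (4R)-3-chloro-4-[(3E,7S)-3,7-dimethyl-2-(phenylsulfonyl)-7-[(triethylsilyl)oxy]nona-3,8-dien-1-yl]-3,5,5-trimethylcyclohexan-1-one | C=C[C@@](C)(O[Si](CC)(CC)CC)CC/C=C(\C)C(S(=O)(=O)c1ccccc1)C[C@@H]2C(C)(C)CC(=O)CC2(C)Cl
F2 | step 11 | {[(1S,4R,5S)-4-(iodomethyl)-3,3,5-trimethylbicyclo[3.1.0]hexan-1-yl]oxy}trimethylsilane | IC[C@@H]1C(C)(C)C[C@@]2(O[Si](C)(C)C)C[C@@]12C
F3 | step 16 | (2S,4aR,8R,8aR)-8-[(3S)-3-hydroxy-3-methylpent-4-en-1-yl]-4,4,7,8a-tetramethyl-1,2,3,4,4a,5,8,8a-octahydronaphthalen-2-ol | C=C[C@@](C)(O)CC[C@@H]1C(C)=CC[C@@H]2C(C)(C)C[C@H](O)C[C@@]12C
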